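**Retrosynthetic overview**
1. Bongardol ⇒ ester C–O disconnection into octacosanoic acid (used as its acid chloride) and tyrosol, with the phenol masked as a benzyl ether that is removed last.
2. Octacosanoic acid ⇒ 7-oxooctacosanoic acid (Wolff–Kishner) ⇒ a β-keto diester (hydrolysis and decarboxylation).
3. Key C–C bond (C7–C8 of the acid): intermolecular crossed Claisen condensation of the lithium enolate of methyl docosanoate (C22) with methyl 7-chloro-7-oxoheptanoate (C7); 22 + 7 − 1 (CO2) = 28 carbons.
4. No ring is formed; the only ring, the para-substituted benzene, is bought intact in tyrosol.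

Assumption: the target has no stereocentre and no stereogenic double bond, so it is achiral and no stereocontrol is needed; the acyl chain is octacosanoyl (C28).

**Step 1**
Reactants: 1 7-methoxy-7-oxoheptanoic acid (monomethyl pimelate)
Product: 2 methyl 7-chloro-7-oxoheptanoate
Conditions: (COCl)2 (1.3 eq), cat. DMF, CH2Cl2, 0 °C → rt; evaporate
Reagents that add atoms: oxalyl chloride, ClC(=O)C(Cl)=O
Why: DMF-catalysed (Vilsmeier) acid chloride formation by nucleophilic acyl substitution is essentially quantitative, leaves the methyl ester untouched and gives only gaseous by-products.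

**Step 2**
Reactants: 3 methyl docosanoate (2.2 eq); 2 methyl 7-chloro-7-oxoheptanoate (1.0 eq)
Product: 5 dimethyl 2-icosyl-3-oxononanedioate (racemic), via lithium enolate 4 (not isolated)
Conditions: LDA (2.2 eq), THF, −78 °C (briefly −40 °C); then 2, −78 → −20 °C; aq NH4Cl; chromatography (excess 3 recovered)
Reagents that add atoms: none
Why: Crossed Claisen condensation (C-acylation of a preformed ester lithium enolate by an acyl chloride): the acyl chloride is far more electrophilic than either methyl ester at −78 °C, the second equivalent of enolate deprotonates the β-keto ester and so stops double acylation, and the new C2 stereocentre is formed racemic and erased in step 3.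

**Step 3**
Reactants: 5 dimethyl 2-icosyl-3-oxononanedioate
Product: 7 7-oxooctacosanoic acid, via keto diacid 6 (not isolated)
Conditions: AcOH, conc. HCl, H2O (4:1:1), reflux, 16 h; crystallise
Reagents that add atoms: water, O
Why: Acid-catalysed ester hydrolysis followed by decarboxylation of the β-keto acid (ketonic cleavage) turns the C2 stereocentre into CH2, and the acidic medium avoids the retro-Claisen cleavage that strong alkali could cause.

**Step 4**
Reactants: 7 7-oxooctacosanoic acid
Product: 9 octacosanoic acid, via hydrazone 8 (not isolated)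
Conditions: N2H4·H2O, KOH, diethylene glycol, 130 °C, then 200 °C (distil off H2O); aq HCl; recrystallise
Reagents that add atoms: none
Why: Wolff–Kishner reduction (Huang-Minlon modification) is the classical high-yielding deoxygenation of long-chain keto acids, and the carboxylate is inert to hydrazine and KOH.

**Step 5**
Reactants: 9 octacosanoic acid
Product: 10 octacosanoyl chloride
Conditions: SOCl2 (3 eq), cat. DMF, toluene, 70 °C; evaporate
Reagents that add atoms: thionyl chloride, O=S(Cl)Cl
Why: Acid chloride formation (nucleophilic acyl substitution) converts the waxy acid into a soluble activated form with only gaseous by-products.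

**Step 6**
Reactants: 11 tyrosol
Product: 12 2-[4-(benzyloxy)phenyl]ethanol
Conditions: BnBr (1.05 eq), K2CO3 (1.5 eq), acetone, reflux
Reagents that add atoms: benzyl bromide, BrCc1ccccc1
Why: Williamson ether synthesis in which K2CO3 deprotonates only the phenol (pKa about 10) and not the primary alcohol (pKa about 16), so O-benzylation is chemoselective.

**Step 7**
Reactants: 10 octacosanoyl chloride; 12 2-[4-(benzyloxy)phenyl]ethanol
Product: 13 2-[4-(benzyloxy)phenyl]ethyl octacosanoate
Conditions: Et3N (1.5 eq), cat. DMAP, CH2Cl2/toluene, 0 → 40 °C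
Reagents that add atoms: none
Why: DMAP-catalysed acylation of a primary alcohol by an acid chloride (nucleophilic acyl substitution) is fast and irreversible, and the only competing nucleophile, the phenol, is blocked as its benzyl ether.

**Step 8**
Reactants: 13 2-[4-(benzyloxy)phenyl]ethyl octacosanoate
Product: 14 Bongardol
Conditions: H2 (1 atm), 10% Pd/C, THF/EtOAc (1:1), 40 °C
Reagents that add atoms: none
Why: Catalytic hydrogenolysis cleaves the benzyl aryl ether, while the homobenzylic ester C–O bond, the saturated chain and the arene are inert under 1 atm H2 over Pd/C; the target has no stereocentre to set.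

**Compound list**
1 | 7-methoxy-7-oxoheptanoic acid (monomethyl pimelate) | COC(=O)CCCCCC(=O)O | starting material
2 | methyl 7-chloro-7-oxoheptanoate | COC(=O)CCCCCC(Cl)=O | intermediate
3 | methyl docosanoate (methyl behenate) | CCCCCCCCCCCCCCCCCCCCCC(=O)OC | starting material
4 | lithium enolate of methyl docosanoate (lithium 1-methoxydocos-1-en-1-olate, E/Z immaterial, not isolated) | CCCCCCCCCCCCCCCCCCCCC=C(OC)[O-].[Li+] | intermediate
5 | dimethyl 2-icosyl-3-oxononanedioate (racemic at C2) | CCCCCCCCCCCCCCCCCCCCC(C(=O)OC)C(=O)CCCCCC(=O)OC | intermediate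
6 | 2-icosyl-3-oxononanedioic acid (racemic, not isolated) | CCCCCCCCCCCCCCCCCCCCC(C(=O)O)C(=O)CCCCCC(=O)O | intermediate
7 | 7-oxooctacosanoic acid | CCCCCCCCCCCCCCCCCCCCCC(=O)CCCCCC(=O)O | intermediate
8 | 7-hydrazinylideneoctacosanoic acid (hydrazone, potassium salt in the flask, E/Z immaterial, not isolated) | CCCCCCCCCCCCCCCCCCCCCC(=NN)CCCCCC(=O)O | intermediate
9 | octacosanoic acid | CCCCCCCCCCCCCCCCCCCCCCCCCCCC(=O)O | intermediate
10 | octacosanoyl chloride | CCCCCCCCCCCCCCCCCCCCCCCCCCCC(Cl)=O | intermediate
11 | tyrosol (4-(2-hydroxyethyl)phenol) | OCCc1ccc(O)cc1 | starting material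
12 | 2-[4-(benzyloxy)phenyl]ethanol | OCCc1ccc(OCc2ccccc2)cc1 | intermediate
13 | 2-[4-(benzyloxy)phenyl]ethyl octacosanoate | CCCCCCCCCCCCCCCCCCCCCCCCCCCC(=O)OCCc1ccc(OCc2ccccc2)cc1 | intermediate
14 | Bongardol (2-(4-hydroxyphenyl)ethyl octacosanoate, achiral) | CCCCCCCCCCCCCCCCCCCCCCCCCCCC(=O)OCCc1ccc(O)cc1 | target

**Step count**
Total steps: 8. Longest linear sequence: 7 (steps 1, 2, 3, 4, 5, 7, 8; step 6 is a one-step side branch).

**Steps most likely to fail, with fallbacks**

Step 2 (crossed Claisen). Risks are poor solubility of the C22 enolate at −78 °C, self-condensation of 3, and O-acylation. The fallback makes the same C7–C8 bond by a Stork–Hünig enamine acylation followed by ring opening. It sets out from 3 and comes back to the route at 7, so 1, 2, 5 and 6 are no longer needed. Saponification of 3 (NaOH, aq EtOH, reflux; HCl) gives docosanoic acid F1. SOCl2 with cat. DMF in toluene at 70 °C gives docosanoyl chloride F2. F2 acylates commercial 4-(cyclohex-1-en-1-yl)morpholine (Et3N, CHCl3, 35 °C) to the acylated enamine 1-[2-(morpholin-4-yl)cyclohex-1-en-1-yl]docosan-1-one F3. Aqueous HCl in the same pot hydrolyses F3 to 2-docosanoylcyclohexan-1-one F4. Retro-Claisen ring opening of F4 (aq KOH, reflux; then H3O+) gives 7.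

Step 3 (hydrolysis and decarboxylation). Risks are incomplete hydrolysis of the very lipophilic diester in aqueous acid and partial retro-Claisen cleavage. The fallback sets out from 5 and comes back at 7. Krapcho demethoxycarbonylation (LiCl, wet DMSO, 150 °C) removes only the β-keto ester group by SN2 attack of chloride on its methyl group, giving methyl 7-oxooctacosanoate F5. Mild saponification (LiOH, THF/MeOH/H2O, 50 °C; H3O+) then gives 7.

Step 4 (Wolff–Kishner). Risks are foaming and poor solubility of the C28 soap in glycol, and incomplete reduction or azine formation. The fallback sets out from 7 and comes back at 9. Thioketalisation (ethane-1,2-dithiol, BF3·OEt2, CH2Cl2/AcOH, rt) gives 6-(2-henicosyl-1,3-dithiolan-2-yl)hexanoic acid F6. Raney nickel desulfurisation (W-2 Raney Ni, EtOH, reflux) then gives 9.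

**Further compounds**
F1 | step 2 | docosanoic acid | CCCCCCCCCCCCCCCCCCCCCC(=O)O
F2 | step 2 | docosanoyl chloride | CCCCCCCCCCCCCCCCCCCCCC(Cl)=O
F3 | step 2 | 1-[2-(morpholin-4-yl)cyclohex-1-en-1-yl]docosan-1-one | CCCCCCCCCCCCCCCCCCCCCC(=O)C1=C(CCCC1)N1CCOCC1
F4 | step 2 | 2-docosanoylcyclohexan-1-one (racemic, largely enolised) | CCCCCCCCCCCCCCCCCCCCCC(=O)C1CCCCC1=O
F5 | step 3 | methyl 7-oxooctacosanoate | CCCCCCCCCCCCCCCCCCCCCC(=O)CCCCCC(=O)OC
F6 | step 4 | 6-(2-henicosyl-1,3-dithiolan-2-yl)hexanoic acid | CCCCCCCCCCCCCCCCCCCCCC1(CCCCCC(=O)O)SCCS1
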